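With the skeleton numbered as tricyclo[5.4.0.0²,⁸]undecane (C2 quaternary methyl carbon, C4/C5 ester carbons, C6 gem-dimethyl carbon, C9 ketone), the route rests on disconnecting C6–C7 within the seven-membered ring C2–C3–C4–C5–C6–C7–C8. The precursor is a bicyclo[3.1.1]heptan-6-one carrying a four-carbon isopropenyl ketone arm on the opposite one-carbon bridge, made in one step by a vinylketene [2+2] cycloaddition of an acyclic acid. A copper hydride reductive aldol cyclisation then closes the seven-membered ring, creates quaternary C6 and sets C7. It exploits the cis-1,3 relation across the cyclobutane C1–C2–C8–C7 between the C2 arm and the strained C7 carbonyl, so the enolate reaches one carbonyl face only.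

Key step: step 9

Remark: the target is taken as the SMILES defines it, (1S,2R,4S,5S,7S,8R,11R). All tricyclic compounds keep the target numbering given above, even where a strict name would number differently; their SMILES are authoritative.

Step 1
Reactants: 1 pent-4-ynoic acid
Product: 2 N-methoxy-N-methylpent-4-ynamide
Conditions: MeNHOMe·HCl, EDC·HCl, HOBt, Et3N, CH2Cl2, 0 °C to rt
Reagents that add atoms: N,O-dimethylhydroxylamine hydrochloride, CNOC.Cl
Why: Carbodiimide amide coupling gives the N-methoxy-N-methylamide that later serves in a Weinreb ketone synthesis; no stereocentre is formed.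

Step 2
Reactants: 2 N-methoxy-N-methylpent-4-ynamide
Product: 4 (4E)-5-iodo-N-methoxy-N,4-dimethylpent-4-enamide, via alkenylalane 3 (not isolated)
Conditions: AlMe3 (3 equiv), Cp2ZrCl2 (0.25 equiv), CH2Cl2, 0 °C to rt; then I2, THF, −30 °C
Reagents that add atoms: trimethylaluminium, C[Al](C)C; iodine, II
Why: Zirconium-catalysed carboalumination (Negishi) adds methyl and aluminium syn across the terminal alkyne with aluminium on the terminal carbon, and iodinolysis with retention should give the E trisubstituted alkenyl iodide that later fixes the geometry at C2.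

Step 3
Reactants: 4 (4E)-5-iodo-N-methoxy-N,4-dimethylpent-4-enamide
Product: 5 (4E)-N-methoxy-N,4-dimethyl-5-(4,4,5,5-tetramethyl-1,3,2-dioxaborolan-2-yl)pent-4-enamide
Conditions: B2pin2, PdCl2(PPh3)2 (3 mol %), PPh3, KOPh, toluene, 50 °C
Reagents that add atoms: bis(pinacolato)diboron, CC1(C)OB(OC1(C)C)B1OC(C)(C)C(C)(C)O1
Why: Miyaura borylation of an alkenyl iodide proceeds with retention of alkene geometry and should leave the amide untouched.

Step 4
Reactants: 5 (4E)-N-methoxy-N,4-dimethyl-5-(4,4,5,5-tetramethyl-1,3,2-dioxaborolan-2-yl)pent-4-enamide; 6 (3E)-pent-3-en-2-one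
Product: 7 (4E,6R)-N-methoxy-N,4,6-trimethyl-8-oxonon-4-enamide
Conditions: [RhCl(C2H4)2]2 (1.5 mol %), (S)-BINAP (3.3 mol %), KOH (0.3 equiv), dioxane/H2O 10:1, 50 °C
Reagents that add atoms: none
Why: Rhodium-catalysed asymmetric conjugate addition (Hayashi–Miyaura reaction) transfers the alkenyl group to the enone face selected by the ligand; by the established model for (S)-BINAP (attack on the α-si face of an E enone) this should set the 6R methyl stereocentre, the future C11.

Step 5
Reactants: 7 (4E,6R)-N-methoxy-N,4,6-trimethyl-8-oxonon-4-enamide; 8 triethyl phosphonoacetate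
Product: 9 ethyl (2E,5R,6E)-10-[methoxy(methyl)amino]-3,5,7-trimethyl-10-oxodeca-2,6-dienoate
Conditions: NaH, THF, 0 °C to reflux; chromatographic removal of the 2Z isomer
Reagents that add atoms: none
Why: Horner–Wadsworth–Emmons olefination of the methyl ketone should favour the E enoate (ester trans to the longer chain), the isomer whose C3 methyl is cis to the carbonyl as the later ketene formation requires.

Step 6
Reactants: 9 ethyl (2E,5R,6E)-10-[methoxy(methyl)amino]-3,5,7-trimethyl-10-oxodeca-2,6-dienoate
Product: 10 (2E,5R,6E)-10-[methoxy(methyl)amino]-3,5,7-trimethyl-10-oxodeca-2,6-dienoic acid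
Conditions: LiOH, THF/MeOH/H2O, rt; then aq. HCl to pH 3
Reagents that add atoms: lithium hydroxide, [Li+].[OH-]
Why: Saponification of the ethyl ester by hydroxide should leave the less electrophilic N-methoxy-N-methylamide intact.

Step 7
Reactants: 10 (2E,5R,6E)-10-[methoxy(methyl)amino]-3,5,7-trimethyl-10-oxodeca-2,6-dienoic acid; 11 isopropenylmagnesium bromide
Product: 12 (2E,5R,6E)-3,5,7,11-tetramethyl-10-oxododeca-2,6,11-trienoic acid
Conditions: CH2=C(CH3)MgBr (3 equiv), THF, −20 to 0 °C; then aq. HCl
Reagents that add atoms: none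
Why: Weinreb ketone synthesis: the first equivalent of Grignard reagent forms the inert carboxylate and the second adds to the amide as a stable chelate that releases the isopropenyl ketone only on work-up, so over-addition is not expected.

Step 8
Reactants: 12 (2E,5R,6E)-3,5,7,11-tetramethyl-10-oxododeca-2,6,11-trienoic acid
Product: 15 (1S,4R,5R,7R)-4,7-dimethyl-7-(4-methyl-3-oxopent-4-en-1-yl)-2-methylidenebicyclo[3.1.1]heptan-6-one, via acid chloride 13 (not isolated), via vinylketene 14 (not isolated)
Conditions: (COCl)2, benzene, rt, then evaporation; slow addition to Et3N (3 equiv), toluene, reflux, high dilution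
Reagents that add atoms: none
Why: 1,4-Elimination of HCl through the methyl group cis to the acyl chloride gives the vinylketene, which should undergo the intramolecular ketene–alkene [2+2] cycloaddition in the bridged sense (carbonyl carbon to the alkene CH, ketene α-carbon to the disubstituted alkene carbon) and so form cyclobutanone and six-membered ring together; allylic 1,3-strain between the C5 stereocentre and the cis methyl of the E alkene leaves one alkene face open, which sets C1, C5 and C7 relative to C4, and suprafacial addition places the side arm on the bridge face turned towards the ketone.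

Step 9
Reactants: 15 (1S,4R,5R,7R)-4,7-dimethyl-7-(4-methyl-3-oxopent-4-en-1-yl)-2-methylidenebicyclo[3.1.1]heptan-6-one
Product: 16 (1R,2R,7R,8S,11R)-7-hydroxy-2,6,6,11-tetramethyl-9-methylidenetricyclo[5.4.0.0²,⁸]undecan-5-one
Conditions: [(Ph3P)CuH]6 (0.4 equiv), toluene, −40 °C to rt; then aq. NH4Cl
Reagents that add atoms: none
Why: Conjugate hydride transfer from copper to the isopropenyl ketone gives regiospecifically the fully substituted copper enolate, whose carbon (the future C6) adds to the C7 cyclobutanone carbonyl, and protonation on work-up gives the aldol. The closest known reaction type is the copper hydride mediated reductive aldol cyclisation of keto enones. The seven-membered ring (C2, C3, C4, C5, C6, C7, C8) closes by 7-exo-trig attack of the enolate carbon on the carbonyl, with the enolate double bond outside the new ring (enolexo). C7 is the only new stereocentre and is fixed by the tether: the arm hangs from the C2 substituent lying cis-1,3 across the cyclobutane over the carbonyl, so C6 can bond only to that face and the hydroxyl is forced to the outer face; C6 becomes quaternary but is not stereogenic. The step needs 1,4- rather than 1,2-hydride delivery, no reduction of the cyclobutanone or the exocyclic methylene, and ring closure faster than enolate quenching; the phosphine copper hydride is selective for enones over saturated ketones and isolated alkenes, no other electrophile is within reach of the enolate, and relief of cyclobutanone strain on rehybridisation of C7 should drive the addition and disfavour retro-aldol.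

Step 10
Reactants: 16 (1R,2R,7R,8S,11R)-7-hydroxy-2,6,6,11-tetramethyl-9-methylidenetricyclo[5.4.0.0²,⁸]undecan-5-one
Product: 17 methyl (1R,2R,7R,8S,11R)-2,6,6,11-tetramethyl-9-methylidene-5-oxotricyclo[5.4.0.0²,⁸]undecan-7-yl oxalate
Conditions: ClC(O)CO2Me, Et3N, DMAP, CH2Cl2, 0 °C to rt
Reagents that add atoms: methyl chlorooxoacetate, COC(=O)C(=O)Cl
Why: Acylation of the tertiary aldol hydroxyl with the small, very reactive oxalyl monoester chloride under nucleophilic catalysis should give the radical precursor without a free alkoxide that could trigger retro-aldol cleavage.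

Step 11
Reactants: 17 methyl (1R,2R,7R,8S,11R)-2,6,6,11-tetramethyl-9-methylidene-5-oxotricyclo[5.4.0.0²,⁸]undecan-7-yl oxalate
Product: 18 (1S,2R,7S,8S,11R)-2,6,6,11-tetramethyl-9-methylidenetricyclo[5.4.0.0²,⁸]undecan-5-one
Conditions: Bu3SnH, AIBN (cat.), toluene, reflux
Reagents that add atoms: none
Why: Barton–McCombie-type radical deoxygenation of the tertiary oxalate gives the C7 cyclobutyl radical, which has no elimination pathway (bridgehead neighbours, quaternary C6) and can take hydrogen only on the outer face, so the C7–H configuration is dictated by the ring.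

Step 12
Reactants: 18 (1S,2R,7S,8S,11R)-2,6,6,11-tetramethyl-9-methylidenetricyclo[5.4.0.0²,⁸]undecan-5-one
Product: 20 (1S,2R,4S,7S,8S,11R)-4-hydroxy-2,6,6,11-tetramethyl-9-methylidenetricyclo[5.4.0.0²,⁸]undecan-5-one, via sodium enolate 19 (not isolated)
Conditions: NaN(SiMe3)2, THF, −78 °C; then [(8,8-dichlorocamphoryl)sulfonyl]oxaziridine (the enantiomer that gives 20), −78 °C; aq. NH4Cl
Reagents that add atoms: [(8,8-dichlorocamphoryl)sulfonyl]oxaziridine, CC1(C)C2CCC13CS(=O)(=O)N4OC34C2(Cl)Cl
Why: Enolisation is possible only towards C4 (C6 is quaternary), and asymmetric enolate hydroxylation by the enantiopure N-sulfonyloxaziridine is reagent-controlled because the substrate offers two nearly equivalent enolate faces; the reagent enantiomer is chosen to deliver oxygen to the face that gives 4S, and the exocyclic methylene is inert to it.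

Step 13
Reactants: 20 (1S,2R,4S,7S,8S,11R)-4-hydroxy-2,6,6,11-tetramethyl-9-methylidenetricyclo[5.4.0.0²,⁸]undecan-5-one
Product: 21 (1S,2R,4S,5S,7S,8S,11R)-2,6,6,11-tetramethyl-9-methylidenetricyclo[5.4.0.0²,⁸]undecane-4,5-diol
Conditions: Me4NBH(OAc)3, MeCN/AcOH, −30 °C
Reagents that add atoms: none
Why: Hydroxyl-directed reduction (Saksena–Evans type): the C4 hydroxyl exchanges onto boron and delivers hydride to the C5 carbonyl from its own face, so the new C5 hydroxyl should be trans to C4–OH (5S).

Step 14
Reactants: 21 (1S,2R,4S,5S,7S,8S,11R)-2,6,6,11-tetramethyl-9-methylidenetricyclo[5.4.0.0²,⁸]undecane-4,5-diol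
Product: 23 (1S,2R,4S,5S,7S,8R,11R)-4,5-dihydroxy-2,6,6,11-tetramethyltricyclo[5.4.0.0²,⁸]undecan-9-one, via ozonide 22 (not isolated)
Conditions: O3, CH2Cl2, −78 °C; then Me2S, −78 °C to rt
Reagents that add atoms: ozone, [O-][O+]=O
Why: Ozonolysis of the only remaining alkene, the exocyclic methylene, with reductive work-up unveils the C9 ketone; the free diol is not touched and the adjacent bridgehead C8 cannot enolise.

Step 15
Reactants: 23 (1S,2R,4S,5S,7S,8R,11R)-4,5-dihydroxy-2,6,6,11-tetramethyltricyclo[5.4.0.0²,⁸]undecan-9-one; 24 angelic acid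
Product: 26 (1S,2R,4S,5S,7S,8R,11R)-2,6,6,11-tetramethyl-9-oxotricyclo[5.4.0.0²,⁸]undecane-4,5-diyl bis[(2Z)-2-methylbut-2-enoate], via mixed anhydride 25 (not isolated)
Conditions: 24 (3 equiv), 2,4,6-trichlorobenzoyl chloride, Et3N, toluene, rt; then 23, 80 °C
Reagents that add atoms: none
Why: Yamaguchi esterification with the preformed mixed anhydride and no nucleophilic catalyst should acylate both secondary hydroxyls while avoiding base-mediated Z to E isomerisation of the angeloyl groups.

Compound list
1 | pent-4-ynoic acid | C#CCCC(=O)O | starting material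
2 | N-methoxy-N-methylpent-4-ynamide | C#CCCC(=O)N(C)OC | intermediate
3 | dimethyl[(1E)-5-[methoxy(methyl)amino]-2-methyl-5-oxopent-1-en-1-yl]alane | C[Al](C)/C=C(\C)CCC(=O)N(C)OC | intermediate
4 | (4E)-5-iodo-N-methoxy-N,4-dimethylpent-4-enamide | I/C=C(\C)CCC(=O)N(C)OC | intermediate
5 | (4E)-N-methoxy-N,4-dimethyl-5-(4,4,5,5-tetramethyl-1,3,2-dioxaborolan-2-yl)pent-4-enamide | CON(C)C(=O)CC/C(C)=C/B1OC(C)(C)C(C)(C)O1 | intermediate
6 | (3E)-pent-3-en-2-one | C/C=C/C(C)=O | starting material
7 | (4E,6R)-N-methoxy-N,4,6-trimethyl-8-oxonon-4-enamide | CC(=O)C[C@@H](C)/C=C(\C)CCC(=O)N(C)OC | intermediate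
8 | triethyl phosphonoacetate | CCOC(=O)CP(=O)(OCC)OCC | starting material
9 | ethyl (2E,5R,6E)-10-[methoxy(methyl)amino]-3,5,7-trimethyl-10-oxodeca-2,6-dienoate | CCOC(=O)/C=C(\C)C[C@@H](C)/C=C(\C)CCC(=O)N(C)OC | intermediate
10 | (2E,5R,6E)-10-[methoxy(methyl)amino]-3,5,7-trimethyl-10-oxodeca-2,6-dienoic acid | OC(=O)/C=C(\C)C[C@@H](C)/C=C(\C)CCC(=O)N(C)OC | intermediate
11 | isopropenylmagnesium bromide | CC(=C)[Mg]Br | starting material
12 | (2E,5R,6E)-3,5,7,11-tetramethyl-10-oxododeca-2,6,11-trienoic acid | OC(=O)/C=C(\C)C[C@@H](C)/C=C(\C)CCC(=O)C(C)=C | intermediate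
13 | (2E,5R,6E)-3,5,7,11-tetramethyl-10-oxododeca-2,6,11-trienoyl chloride | ClC(=O)/C=C(\C)C[C@@H](C)/C=C(\C)CCC(=O)C(C)=C | intermediate
14 | (5R,6E)-5,7,11-trimethyl-3-methylidene-10-oxododeca-1,6,11-trien-1-one (vinylketene) | O=C=CC(=C)C[C@@H](C)/C=C(\C)CCC(=O)C(C)=C | intermediate
15 | (1S,4R,5R,7R)-4,7-dimethyl-7-(4-methyl-3-oxopent-4-en-1-yl)-2-methylidenebicyclo[3.1.1]heptan-6-one | C=C(C)C(=O)CC[C@]1(C)[C@@H]2C(=O)[C@H]1C(=C)C[C@H]2C | intermediate
16 | (1R,2R,7R,8S,11R)-7-hydroxy-2,6,6,11-tetramethyl-9-methylidenetricyclo[5.4.0.0²,⁸]undecan-5-one | C1C[C@]2(C)[C@@H]3[C@@](O)([C@H]2C(=C)C[C@H]3C)C(C)(C)C1=O | intermediate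
17 | methyl (1R,2R,7R,8S,11R)-2,6,6,11-tetramethyl-9-methylidene-5-oxotricyclo[5.4.0.0²,⁸]undecan-7-yl oxalate | C1C[C@]2(C)[C@@H]3[C@@](OC(=O)C(=O)OC)([C@H]2C(=C)C[C@H]3C)C(C)(C)C1=O | intermediate
18 | (1S,2R,7S,8S,11R)-2,6,6,11-tetramethyl-9-methylidenetricyclo[5.4.0.0²,⁸]undecan-5-one | C1C[C@]2(C)[C@@H]3[C@@H]([C@H]2C(=C)C[C@H]3C)C(C)(C)C1=O | intermediate
19 | sodium 2,6,6,11-tetramethyl-9-methylidenetricyclo[5.4.0.0²,⁸]undec-4-en-5-olate, skeleton configured as in 18 | [Na]OC1=CC[C@]2(C)[C@@H]3[C@@H]([C@H]2C(=C)C[C@H]3C)C1(C)C | intermediate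
20 | (1S,2R,4S,7S,8S,11R)-4-hydroxy-2,6,6,11-tetramethyl-9-methylidenetricyclo[5.4.0.0²,⁸]undecan-5-one | O[C@H]1C[C@]2(C)[C@@H]3[C@@H]([C@H]2C(=C)C[C@H]3C)C(C)(C)C1=O | intermediate
21 | (1S,2R,4S,5S,7S,8S,11R)-2,6,6,11-tetramethyl-9-methylidenetricyclo[5.4.0.0²,⁸]undecane-4,5-diol | O[C@H]1C[C@]2(C)[C@@H]3[C@@H]([C@H]2C(=C)C[C@H]3C)C(C)(C)[C@@H]1O | intermediate
22 | secondary ozonide of 21 (spiro-1,2,4-trioxolane at C9, either spiro epimer; other centres as in 21) | O[C@H]1C[C@]2(C)[C@@H]3[C@@H]([C@H]2C4(OCOO4)C[C@H]3C)C(C)(C)[C@@H]1O | intermediate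
23 | (1S,2R,4S,5S,7S,8R,11R)-4,5-dihydroxy-2,6,6,11-tetramethyltricyclo[5.4.0.0²,⁸]undecan-9-one | O[C@H]1C[C@]2(C)[C@@H]3[C@@H]([C@H]2C(=O)C[C@H]3C)C(C)(C)[C@@H]1O | intermediate
24 | angelic acid, (2Z)-2-methylbut-2-enoic acid | C/C=C(/C)C(=O)O | starting material
25 | (2Z)-2-methylbut-2-enoic 2,4,6-trichlorobenzoic anhydride | C/C=C(/C)C(=O)OC(=O)c1c(Cl)cc(Cl)cc1Cl | intermediate
26 | (1S,2R,4S,5S,7S,8R,11R)-2,6,6,11-tetramethyl-9-oxotricyclo[5.4.0.0²,⁸]undecane-4,5-diyl bis[(2Z)-2-methylbut-2-enoate] | C/C=C(/C)C(=O)O[C@H]1C[C@]2(C)[C@@H]3[C@@H]([C@H]2C(=O)C[C@H]3C)C(C)(C)[C@@H]1OC(=O)/C(C)=C\C | target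

Total step count: 15. Longest linear sequence: 15 steps (1 to 26).

Steps most likely to fail

Step 9 (key step). The copper enolate may be quenched faster than it closes the seven-membered ring, so that only conjugate reduction to the open isopropyl ketone occurs, or hydride may attack the cyclobutanone. The fallback sets out from 15: copper-hydride-catalysed 1,4-hydrosilylation ([(Ph3P)CuH]6 cat., PhMe2SiH, toluene) is stopped at the isolable tetrasubstituted silyl enol ether, 7-{3-[dimethyl(phenyl)silyloxy]-4-methylpent-3-en-1-yl}-4,7-dimethyl-2-methylidenebicyclo[3.1.1]heptan-6-one F1. A separate Lewis-acid step (TiCl4, CH2Cl2, −78 °C, intramolecular Mukaiyama aldol addition) then activates the cyclobutanone and forms C6–C7, coming back to the route at 16.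

Step 12. Facial discrimination in the oxygen transfer may be poor, because the two faces of the C4=C5 enolate differ only through remote groups, and the acyloin may epimerise under base. The fallback sets out from 18: hydroxylation of the sodium enolate with racemic 3-phenyl-2-(phenylsulfonyl)oxaziridine gives 4-hydroxy-2,6,6,11-tetramethyl-9-methylidenetricyclo[5.4.0.0²,⁸]undecan-5-one as both C4 epimers F5. Dess–Martin oxidation gives the 1,2-diketone, 2,6,6,11-tetramethyl-9-methylidenetricyclo[5.4.0.0²,⁸]undecane-4,5-dione F6, in which C4 is no longer stereogenic. Asymmetric transfer hydrogenation (RuCl(p-cymene)[(S,S)-TsDPEN], HCO2H/Et3N, the ligand antipode being the one that gives 4S,5S) should then reduce both carbonyls under catalyst control to the trans diol, coming back to the route at 21 and bypassing step 13.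

Step 10. The very hindered tertiary hydroxyl may fail to acylate, or the new ring may open by retro-aldol cleavage under the basic acylation conditions. The fallback sets out from 16: NaBH4 in MeOH reduces the C5 ketone to 2,6,6,11-tetramethyl-9-methylidenetricyclo[5.4.0.0²,⁸]undecane-5,7-diol (both C5 epimers) F2. 1,1′-Thiocarbonyldiimidazole acylates the secondary hydroxyl and then closes intramolecularly onto the tertiary one, giving the cyclic 5,7-thionocarbonate F3. Bu3SnH/AIBN cleaves this ring at the tertiary C7–O bond (more stable radical), and hydrolysis gives 2,6,6,11-tetramethyl-9-methylidenetricyclo[5.4.0.0²,⁸]undecan-5-ol F4. Dess–Martin oxidation comes back to the route at 18.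

Further compounds
F1 | step 9 | 7-{3-[dimethyl(phenyl)silyloxy]-4-methylpent-3-en-1-yl}-4,7-dimethyl-2-methylidenebicyclo[3.1.1]heptan-6-one, configured as 15 | CC(C)=C(O[Si](C)(C)c1ccccc1)CC[C@]1(C)[C@@H]2C(=O)[C@H]1C(=C)C[C@H]2C
F2 | step 10 | 2,6,6,11-tetramethyl-9-methylidenetricyclo[5.4.0.0²,⁸]undecane-5,7-diol, both C5 epimers, other centres as in 16 | C1C[C@]2(C)[C@@H]3[C@@](O)([C@H]2C(=C)C[C@H]3C)C(C)(C)C1O
F3 | step 10 | cyclic 5,7-thionocarbonate of F2 | C1C[C@]2(C)[C@@H]3[C@@]4(OC(=S)OC1C4(C)C)[C@H]2C(=C)C[C@H]3C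
F4 | step 10 | 2,6,6,11-tetramethyl-9-methylidenetricyclo[5.4.0.0²,⁸]undecan-5-ol, both C5 epimers, other centres as in 18 | C1C[C@]2(C)[C@@H]3[C@@H]([C@H]2C(=C)C[C@H]3C)C(C)(C)C1O
F5 | step 12 | 4-hydroxy-2,6,6,11-tetramethyl-9-methylidenetricyclo[5.4.0.0²,⁸]undecan-5-one, both C4 epimers, other centres as in 18 | OC1C[C@]2(C)[C@@H]3[C@@H]([C@H]2C(=C)C[C@H]3C)C(C)(C)C1=O
F6 | step 12 | 2,6,6,11-tetramethyl-9-methylidenetricyclo[5.4.0.0²,⁸]undecane-4,5-dione, centres as in 18 | O=C1C[C@]2(C)[C@@H]3[C@@H]([C@H]2C(=C)C[C@H]3C)C(C)(C)C1=O
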